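The vessel holds starting material in one phase and, in a second phase a quarter of its volume, the reagent.

| flask | starting material | reagent in the second phase | remark | time | volume of the second phase over the first |
|---|---|---|---|---|---|
| Tuesday's | 0.025 M | 0.060 M | run made earlier |  |  |
| Thursday's | 0.10 M | 0.060 M | run made earlier |  |  |
| Friday's | 0.050 M | 0.12 M | run made earlier |  |  |
| flask | 0.050 M | 0.0600 M |  | 6.0 min | 0.25 |

- Tuesday's (time / min: target / %, starting material / %): 1.33: 8, 92; 2.50: 12, 87; 4.00: 19, 78; 5.00: 23, 70
- Thursday's (time / min: target / %, starting material / %): 0.667: 1, 96; 1.50: 8, 91; 3.00: 11, 84; 5.00: 21, 78
- Friday's (time / min: target / %, starting material / %): 0.417: 4, 97; 0.833: 5, 94; 2.00: 15, 79; 5.00: 27, 55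

(scatter of a reading: 1.5 percentage points)

- in the second phase: reagent in the second phase; everything else is in the first
- charges count per volume of the first phase; a concentration in a rate is the amount of a species over the volume of its own phase; every rate counts per litre of the first phase
- the earlier runs hold the two phases in the same ratio of volumes as the flask asked about

- how much target there is at 6.0 min, in percent of the starting material charged
- part of the starting material charged that has reacted at 6.0 min

Friday's run had the flask's charge of starting material, so I started from its last reading. Treating the decay as pseudo-first-order, I scaled it in proportion to reagent charge and time and got E = 0.359 for the flask. This is its exposure, the natural logarithm of starting material charged over starting material left. That put the part reacted at 30.1 %.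

I then tested whether one number was enough. At equal reagent and time, Tuesday's run read 0.357 and Thursday's 0.248, so exposure was lower with more starting material charged. Those runs bracket the flask's charge, and their geometric mean, scaled to 6.0 min, gave 0.357.

At 5.00 min in Friday's run, the readings put 40.0 % of what had reacted as not target. I took that share as a correction growing with E, which gave 24.0 % for the flask and so 22.9 % target.

The forecast, slightly lower, gave 22.5 % target and 29.5 % reacted, judging that “the target is overreacting with reagent”. The flask gave 21.9 % target and 29.4 % reacted.

    reagent in the reaction phase + target → over-reacted product (k = 2.50 M⁻¹ min⁻¹)
    starting material + reagent in the reaction phase → target (k = 1.50 M⁻¹ min⁻¹)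
    reagent in the reaction phase → decomposed reagent (k = 0.0280 min⁻¹)
    reagent in the reaction phase ⇌ reagent in the second phase, rate k4*([reagent in the reaction phase] - [reagent in the second phase]/K4) per volume of the first phase (partition coefficient = 0.360, kL = 0.160 min⁻¹)

The flask's exposure came to 0.348. At 3.00 min in the flask, reagent in the second phase stood at 7.10 % of its own charge and reagent in the reaction phase at 0.0429 M, and half of the making of target up to 6.00 min had been done by 2.67 min. Scaled by time to 25 min, E gives 1.50, but the neighbouring flask with the same charges, read at that time, reached 0.768, with 46.4 % starting material left and reagent in the reaction phase at 0.00543 M.

(The numbers in the tables were computed for substances that don't exist; the scatter is artificial.)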